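**Plan**
Retrosynthesis: first the two Si–O bonds of a temporary di-tert-butylsilylene on O5/O5′ are cut; then O1–C2 and C3–C4 of both pyran rings at once (two o-quinone methides plus two isobutene); then the two benzylic C–N bonds of a bis-Mannich base, the two aryl–CH bonds of the bridge and the aryl–acyl bond.
Forward: phloroglucinol is C-acylated, two units are joined at the 6-methylheptylidene methine, the two hydroxyls para to the ketones are tied into an eight-membered dioxasilocine, both remaining ring carbons are aminomethylated, both pyrans close together, and HF removes silicon.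
Enabling feature: in each chroman, C4a lies between O–C5 and O–C8a, and only O–C8a (beside the acylated C8) is a pyran oxygen. The two C5 oxygens sit ortho to the bridging methine on C6/C6′ and face each other, so one silicon atom can span them and leave O–C8a as the only oxygen able to form the oxadiene C4=C4a–C8a=O1.
Stereochemistry: both (R) centres come from (R)-2-methylbutanoic acid and pass only through conditions that should not enolise the ketone; the key step creates no stereocentre.

Key step: step 6

Remark: the bridging methine carries two aryl groups of identical constitution and configuration, so it is not a stereocentre and no isomers arise from it; chroman numbering is used for 14 and 15, phloroglucinol numbering (acyl-bearing carbon = C1) for earlier compounds.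

**Step 1**
Reactants: 1 (R)-2-methylbutanoic acid
Product: 2 (R)-2-methylbutanoyl chloride
Conditions: (COCl)2, cat. DMF, CH2Cl2, 0 °C to rt; volatiles removed, used crude
Reagents that add atoms: oxalyl chloride, O=C(Cl)C(Cl)=O
Why: Acid chloride formation through the DMF-derived chloroiminium (Vilsmeier-type) catalyst runs without base, so no ketene can form and the α-stereocentre should be retained.

**Step 2**
Reactants: 2 (R)-2-methylbutanoyl chloride; 3 phloroglucinol
Product: 4 (2R)-2-methyl-1-(2,4,6-trihydroxyphenyl)butan-1-one
Conditions: AlCl3 (4 equiv), PhNO2–CH2Cl2, 0 to 40 °C; aq HCl work-up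
Reagents that add atoms: none
Why: Friedel–Crafts C-acylation of the threefold-symmetric triphenol should stop at the monoketone because the chelated acyl group deactivates the ring, and adding the acid chloride to the preformed aluminium phenoxide at low temperature should leave the α-stereocentre intact (to be checked by chiral HPLC).

**Step 3**
Reactants: 4 (2R)-2-methyl-1-(2,4,6-trihydroxyphenyl)butan-1-one (3 equiv, excess recovered); 5 6-methylheptanal
Product: 7 3,3′-(6-methylheptane-1,1-diyl)-bridged bis(acylphloroglucinol), via alkylidene o-quinone methide 6 (not isolated)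
Conditions: NaOAc, AcOH, 60 °C
Reagents that add atoms: none
Why: Buffered Knoevenagel-type condensation of the aldehyde at a ring carbon of 4 gives the alkylidene o-quinone methide 6, which a second molecule of 4 captures by Michael (Friedel–Crafts-type) addition; C3 and C5 of 4 are equivalent so only one constitution can form, and the excess of 4 limits chain growth.

**Step 4**
Reactants: 7 bridged bis(acylphloroglucinol); 8 di-tert-butylsilyl bis(trifluoromethanesulfonate)
Product: 9 6,6-di-tert-butyl-1,3,9,11-tetrahydroxy-2,10-bis[(2R)-2-methylbutanoyl]-12-(5-methylhexyl)-12H-dibenzo[d,g][1,3,2]dioxasilocine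
Conditions: tBu2Si(OTf)2 (1.05 equiv, slow addition), 2,6-lutidine, DMF (dilute), −40 to 0 °C
Reagents that add atoms: none
Why: Cyclic silylene formation from a 2,2′-alkylidenebisphenol should bridge the two hydroxyls para to the ketones, because they are the most acidic, are not chelated to a carbonyl and lie on the same side of the bridging methine, whereas the four hydroxyls ortho to the ketones are less acidic and hydrogen-bonded or flanked on both sides.

**Step 5**
Reactants: 9 silylene-bridged tetraphenol
Product: 10 4,8-bis[(dimethylamino)methyl] derivative of 9 (bis-Mannich base)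
Conditions: Me2N=CH2+ I− (2.5 equiv), CH2Cl2–MeCN, rt to 40 °C; aq NaHCO3 wash
Reagents that add atoms: N,N-dimethylmethyleneiminium iodide, C=[N+](C)C.[I-]
Why: Twofold Mannich aminomethylation by the preformed iminium ion can only occur at the single unsubstituted carbon of each ring, which is ortho and para to free hydroxyls, while the hindered chelated ketones should not enolise and the silylene is inert to these non-nucleophilic conditions.

**Step 6**
Reactants: 10 bis-Mannich base; 11 isobutene (2-methylpropene, large excess)
Product: 14 5,5′-O-(di-tert-butylsilanediyl) derivative of the target, via bis(trimethylammonium) diiodide 12 (not isolated), via bis(o-quinone methide) 13 (not isolated)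
Conditions: MeI, THF, rt, then evaporation; isobutene (condensed, excess), powdered NaHCO3, MeCN–CH2Cl2, sealed pressure tube, 50 °C
Reagents that add atoms: none
Why: N-Methylation turns each benzylic amine into a trimethylammonium leaving group, and hydrogencarbonate then removes the proton of the neighbouring hydroxyl (the future O1, the only free hydroxyl ortho to the CH2), so trimethylamine leaves by 1,4-elimination and an acyl-conjugated o-quinone methide (C4=C4a–C8a=O1) is released slowly on each ring. Each electron-poor oxadiene adds isobutene in an inverse-electron-demand hetero-Diels–Alder reaction, the reaction type known for acylphloroglucinol o-quinone methides with unactivated 1,1-disubstituted alkenes. Both pyran rings close by intermolecular [4+2] cycloaddition, C3–C4 and O1–C2 forming in one asynchronous event in which the alkene CH2 bonds to C4 and the oxygen to the carbon that develops tertiary cation character, which fixes the 2,2-dimethyl pattern. No stereocentre is created, and the two (R) α-carbons should not be touched by hydrogencarbonate at 50 °C. The selectivity needed is regiochemical, O–C8a against O–C5 as ring oxygen, and it is secured because both C5 oxygens are locked in the dioxasilocine ring and can neither become the quinone methide carbonyl nor attack the cationic terminus; the hydroxyl para to the methylene can at most give a tautomeric para-quinone methide that cannot cyclise and funnels back to the same pyran. The large excess of alkene and the slow, heterogeneous release of the diene should keep self-condensation low.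

**Step 7**
Reactants: 14 silylene-protected bis-chroman
Product: 15 target, 1,1′-[(6-methylheptane-1,1-diyl)bis(5,7-dihydroxy-2,2-dimethylchromane-6,8-diyl)]bis[(2R)-2-methylbutan-1-one]
Conditions: HF·pyridine, THF–pyridine, 0 °C to rt
Reagents that add atoms: none
Why: Fluoride-driven cleavage of the two aryl Si–O bonds, the standard removal of a di-tert-butylsilylene, is driven by Si–F bond formation and should leave the ketones, the chroman ethers and the α-stereocentres unaffected under these weakly acidic conditions.

**Compound list**
1 | (R)-2-methylbutanoic acid | CC[C@@H](C)C(=O)O | starting material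
2 | (R)-2-methylbutanoyl chloride | CC[C@@H](C)C(=O)Cl | intermediate
3 | phloroglucinol (benzene-1,3,5-triol) | Oc1cc(O)cc(O)c1 | starting material
4 | (2R)-2-methyl-1-(2,4,6-trihydroxyphenyl)butan-1-one | CC[C@@H](C)C(=O)c1c(O)cc(O)cc1O | intermediate
5 | 6-methylheptanal | CC(C)CCCCC=O | starting material
6 | 3,5-dihydroxy-4-[(2R)-2-methylbutanoyl]-6-(6-methylheptylidene)cyclohexa-2,4-dien-1-one (alkylidene o-quinone methide, formed in the flask in step 3) | CC[C@@H](C)C(=O)C1=C(O)C(=CCCCCC(C)C)C(=O)C=C1O | intermediate
7 | 1,1′-[(6-methylheptane-1,1-diyl)bis(2,4,6-trihydroxybenzene-3,1-diyl)]bis[(2R)-2-methylbutan-1-one] | CC(C)CCCCC(c1c(O)cc(O)c(C(=O)[C@H](C)CC)c1O)c1c(O)cc(O)c(C(=O)[C@H](C)CC)c1O | intermediate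
8 | di-tert-butylsilyl bis(trifluoromethanesulfonate) | CC(C)(C)[Si](OS(=O)(=O)C(F)(F)F)(OS(=O)(=O)C(F)(F)F)C(C)(C)C | starting material
9 | 6,6-di-tert-butyl-1,3,9,11-tetrahydroxy-2,10-bis[(2R)-2-methylbutanoyl]-12-(5-methylhexyl)-12H-dibenzo[d,g][1,3,2]dioxasilocine | CC(C)CCCCC1c2c(O)c(C(=O)[C@H](C)CC)c(O)cc2O[Si](C(C)(C)C)(C(C)(C)C)Oc2cc(O)c(C(=O)[C@H](C)CC)c(O)c21 | intermediate
10 | 4,8-bis[(dimethylamino)methyl] derivative of 9 (bis-Mannich base) | CC(C)CCCCC1c2c(O)c(C(=O)[C@H](C)CC)c(O)c(CN(C)C)c2O[Si](C(C)(C)C)(C(C)(C)C)Oc2c1c(O)c(C(=O)[C@H](C)CC)c(O)c2CN(C)C | intermediate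
11 | isobutene (2-methylpropene) | CC(C)=C | starting material
12 | 4,8-bis[(trimethylammonio)methyl] diiodide of 9 (formed in the flask in step 6) | CC(C)CCCCC1c2c(O)c(C(=O)[C@H](C)CC)c(O)c(C[N+](C)(C)C)c2O[Si](C(C)(C)C)(C(C)(C)C)Oc2c1c(O)c(C(=O)[C@H](C)CC)c(O)c2C[N+](C)(C)C.[I-].[I-] | intermediate
13 | bis(o-quinone methide): each ring of 9 with an exocyclic methylene at C4/C8 and a carbonyl at C3/C9 (formed in the flask in step 6) | CC(C)CCCCC1C2=C(O[Si](C(C)(C)C)(C(C)(C)C)OC3=C1C(O)=C(C(=O)[C@H](C)CC)C(=O)C3=C)C(=C)C(=O)C(C(=O)[C@H](C)CC)=C2O | intermediate
14 | 5,5′-O-(di-tert-butylsilanediyl) derivative of the target (two 2,2-dimethylpyran rings fused to the dioxasilocine core) | CC(C)CCCCC1c2c(O)c(C(=O)[C@H](C)CC)c3OC(C)(C)CCc3c2O[Si](C(C)(C)C)(C(C)(C)C)Oc2c1c(O)c(C(=O)[C@H](C)CC)c3OC(C)(C)CCc23 | intermediate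
15 | 1,1′-[(6-methylheptane-1,1-diyl)bis(5,7-dihydroxy-2,2-dimethylchromane-6,8-diyl)]bis[(2R)-2-methylbutan-1-one] | CC[C@@H](C)C(=O)c1c(O)c(C(CCCCC(C)C)c2c(O)c3c(c(C(=O)[C@H](C)CC)c2O)OC(C)(C)CC3)c(O)c2c1OC(C)(C)CC2 | target

**Step count**
Total steps: 7. Longest linear sequence: 7 steps (1 → 2 → 4 → 7 → 9 → 10 → 14 → 15).

**Steps most likely to fail**

Step 6. The slowly released quinone methide may be intercepted by amine, iodide or a phenolic oxygen of a second molecule faster than by the weakly nucleophilic gaseous alkene, or only one of the two rings may cyclise, so that oligomers and half-closed material result. The fallback gives up the cycloaddition and builds each pyran by Friedel–Crafts prenylation followed by acid-catalysed hydroalkoxylation. It sets out from 9: 2-methylbut-3-en-2-ol and BF3·OEt2 in dioxane at rt should C-prenylate the one free carbon of each ring to give the 4,8-bis(3-methylbut-2-en-1-yl) derivative of 9 F1. Amberlyst 15 in toluene at 60 °C should then add the only free ortho hydroxyl of each ring across the prenyl double bond in the Markovnikov sense, the silylene again excluding the other oxygen. The fallback comes back to the route at 14, which goes on to step 7.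

Step 4. The silyl bis(triflate) may react at a hydroxyl ortho to a ketone, bridge the para oxygen of one ring to the ortho oxygen of the other, or link two molecules, so that the wrong oxygens stay free. The fallback installs silicon before the carbon bridge. It sets out from 4: half an equivalent of 8 with 2,6-lutidine in DMF (−20 °C to rt) should silylate only the para hydroxyl, the best precedented selectivity for a 2,4,6-trihydroxyaryl ketone, and give di-tert-butylbis{3,5-dihydroxy-4-[(2R)-2-methylbutanoyl]phenoxy}silane F2. Condensation of F2 with 5 (NaOAc, AcOH–CH2Cl2, 40 °C, high dilution) then makes the second arylation intramolecular, which closes the dioxasilocine ring at carbon and also suppresses chain growth. The fallback comes back to the route at 9.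

Step 3. Chain growth through the remaining free ring carbon of the product and self-aldol condensation of the aldehyde may erode the bis-adduct. The fallback makes the electrophile as an isolable one-to-one adduct. It sets out from 4: 4, 5 and morpholine (EtOH, rt) should give, in a Betti-type three-component Mannich reaction, the morpholine adduct (2R)-2-methyl-1-{2,4,6-trihydroxy-3-[6-methyl-1-(morpholin-4-yl)heptyl]phenyl}butan-1-one F3. Heating F3 with a second portion of 4 (toluene, 80 °C) should expel morpholine through the quinone methide 6 and deliver the bridge with controlled stoichiometry. The fallback comes back to the route at 7.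

**Further compounds**
F1 | step 6 | 4,8-bis(3-methylbut-2-en-1-yl) derivative of 9 | CC(C)CCCCC1c2c(O)c(C(=O)[C@H](C)CC)c(O)c(CC=C(C)C)c2O[Si](C(C)(C)C)(C(C)(C)C)Oc2c1c(O)c(C(=O)[C@H](C)CC)c(O)c2CC=C(C)C
F2 | step 4 | di-tert-butylbis{3,5-dihydroxy-4-[(2R)-2-methylbutanoyl]phenoxy}silane | CC[C@@H](C)C(=O)c1c(O)cc(O[Si](C(C)(C)C)(C(C)(C)C)Oc2cc(O)c(C(=O)[C@H](C)CC)c(O)c2)cc1O
F3 | step 3 | (2R)-2-methyl-1-{2,4,6-trihydroxy-3-[6-methyl-1-(morpholin-4-yl)heptyl]phenyl}butan-1-one (both configurations at the aminoalkyl carbon) | CC[C@@H](C)C(=O)c1c(O)cc(O)c(C(CCCCC(C)C)N2CCOCC2)c1O
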